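**Retrosynthetic overview**

1. Numbering used throughout: core C1 (epoxide C–CH3), C2 (C=O), C3 (CH–O), C4 (CH–side chain), C5 (CH–O), C6 (epoxide CH); side chain C1' (=CH2) to C7'. Last stage: acetonide removal, triple angeloylation of the 3,5,3'-triol, hydroxyl-directed nucleophilic epoxidation of the C6=C1 enone.
2. The 3-hydroxy enone comes from a 7-oxabicyclo[2.2.1]heptan-2-one by β-elimination of its oxygen bridge (C6–O cleaved, C3–O kept).
3. Key disconnection: C5–C6 and C3–C4 by a [4+2] cycloaddition of 3-methoxy-4-methylfuran (C6, C1, C2, C3 and the C3 oxygen) with cyclobut-2-en-1-one (C5, C4, C2', C3'); Baeyer–Villiger oxidation then puts oxygen on C5.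
4. Enabling feature: the C6–C1–C2–C3 run of the six-membered ring carries oxygen on C6, C2 and C3 and methyl on C1, so it is a 3-oxygenated 4-methylfuran opened at one C–O bond; C4/C5 carry a cis carbon substituent and oxygen, so they are a ring-expanded cis-fused cyclobutanone.
5. Ring order: oxygen-bridged cyclohexene with fused cyclobutanone (key step) → γ-lactone → side chain grown from the lactone carbonyl (C3') by Weinreb ketone synthesis, boron aldol (C5') and 1,3-anti reduction (C3') → bridge opening → epoxide.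

Key step: step 4

Assumption: the sense of induction of the oxazaborolidinium catalyst (step 4) and of (+)-Ipc2BCl (step 13) is taken as drawn, the mirror-image catalyst or reagent being used if the opposite sense is found; the C1 methyl epimer of ketal 8 is drawn as the exo-protonation product, and either epimer converges at 24.

**Route**

Step 1
Reactants: 1 3,4-dibromofuran
Product: 3 3-bromo-4-methylfuran, via 4-bromofuran-3-yllithium 2 (not isolated)
Conditions: n-BuLi (1.0 equiv), Et2O, −78 °C; MeI, −78 °C → rt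
Reagents that add atoms: iodomethane CI
Why: Bromine–lithium exchange on one of the two equivalent C–Br bonds at −78 °C and SN2 methylation of the 3-furyllithium should give the monomethyl furan; no stereocentre is formed.

Step 2
Reactants: 3 3-bromo-4-methylfuran
Product: 4 3-methoxy-4-methylfuran
Conditions: NaOMe (3 equiv), CuBr (10 mol%), MeOH/DMF, 100 °C, sealed tube
Reagents that add atoms: sodium methoxide C[O-].[Na+]
Why: Ullmann-type copper-catalysed C–O coupling of the heteroaryl bromide with methoxide should install the methoxy group that marks C2 as the latent ketone and later steers the cycloaddition; no stereocentre is formed.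

Step 3
Reactants: 5 3-bromocyclobutan-1-one
Product: 6 cyclobut-2-en-1-one
Conditions: n-Bu3N (2 equiv), neat, 25 °C, reduced pressure, distilled into a −78 °C trap, used as CH2Cl2 solution
Reagents that add atoms: none
Why: E1cB dehydrobromination of the β-bromo ketone by a hindered tertiary amine should give the strained enone, which is distilled away from the salt as it forms; no stereocentre is formed.

Step 4
Reactants: 4 3-methoxy-4-methylfuran (1.3 equiv), 6 cyclobut-2-en-1-one
Product: 7 endo-7-methoxy-8-methyl-9-oxatricyclo[4.2.1.0(2,5)]non-7-en-3-one (cyclobutanone ring anti to the oxygen bridge)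
Conditions: (S)-1-(2-methylphenyl)-3,3-diphenyltetrahydro-1H,3H-pyrrolo[1,2-c][1,3,2]oxazaborole (20 mol%), HN(SO2CF3)2 (18 mol%), CH2Cl2, −78 °C; Et3N quench at −78 °C
Reagents that add atoms: none
Why: The oxazaborolidinium cation binds the cyclobutenone carbonyl and lowers its LUMO, and the 3-methoxyfuran (HOMO coefficient largest at C2, next to the methoxy carbon) adds across the strained C=C in a concerted, asynchronous normal-demand Diels–Alder reaction that dearomatises the furan; the closest known reactions are Diels–Alder additions of 3-alkoxyfurans to enones and of cyclobutenone to dienes under chiral oxazaborolidinium catalysis. The carbocycle C1–C6 is closed by suprafacial [4+2] addition across the furan 2,5-positions, which leaves the furan oxygen as a one-atom bridge between C3 and C6 and the cyclobutanone cis-fused at C4–C5. C3, C4 and C5 (and the temporary centre C6) are set together: the cis fusion follows from suprafacial addition, the endo position of the four-membered ring (anti to the bridge, hence the C4 substituent trans to the C3 oxygen) from secondary orbital overlap of the bound carbonyl with the diene, and the absolute sense from the aryl groups of the catalyst, which shield one face of the coordinated enone. The regiochemistry needed (enone β-carbon to the furan carbon next to C–OMe, giving C3–C4 and C5–C6) is secured by the methoxy group, which the 4-methyl group opposes only weakly. Endo selectivity and irreversibility should be secured by the low temperature and by the release of cyclobutenone ring strain, which suppresses the retro-Diels–Alder equilibration to exo adducts usual for furans. A stepwise Michael-type pathway that could rearomatise to a 2-alkylfuran is disfavoured because its intermediate would be a strained cyclobutanone enolate.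

Step 5
Reactants: 7 endo-7-methoxy-8-methyl-9-oxatricyclo[4.2.1.0(2,5)]non-7-en-3-one
Product: 8 endo-7,7-dimethoxy-8-endo-methyl-9-oxatricyclo[4.2.1.0(2,5)]nonan-3-one
Conditions: MeOH (10 equiv), PPTS (5 mol%), CH2Cl2, 0 °C; Et3N quench
Reagents that add atoms: methanol CO
Why: Acid-catalysed Markovnikov addition of methanol to the enol ether (ketalisation) should proceed by protonation of C1 from the open exo face (temporary C1 centre, methyl endo) and removes the acid- and peracid-labile vinylogous acetal before the oxidation.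

Step 6
Reactants: 8 endo-7,7-dimethoxy-8-endo-methyl-9-oxatricyclo[4.2.1.0(2,5)]nonan-3-one
Product: 9 8,8-dimethoxy-9-endo-methyl-3,10-dioxatricyclo[5.2.1.0(2,6)]decan-4-one (γ-lactone anti to the oxygen bridge)
Conditions: mCPBA (1.3 equiv), NaHCO3, CH2Cl2, 0 °C
Reagents that add atoms: 3-chloroperoxybenzoic acid O=C(OO)c1cccc(Cl)c1
Why: Baeyer–Villiger oxidation of the strained cyclobutanone should occur by migration of the more substituted ring-fusion carbon C5 with retention, which places oxygen on C5 cis to the C4 carbon substituent.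

Step 7
Reactants: 9 8,8-dimethoxy-9-endo-methyl-3,10-dioxatricyclo[5.2.1.0(2,6)]decan-4-one
Product: 10 N-methoxy-N-methyl-2-(3-endo-hydroxy-6,6-dimethoxy-5-endo-methyl-7-oxabicyclo[2.2.1]heptan-2-endo-yl)acetamide
Conditions: MeNH(OMe)·HCl (3 equiv), i-PrMgCl (6 equiv), THF, −20 → 0 °C; aq. NH4Cl
Reagents that add atoms: N,O-dimethylhydroxylamine hydrochloride CNOC.Cl
Why: Aminolysis of the γ-lactone by the chloromagnesium amide (Weinreb amide formation) should free the C5 hydroxyl and turn the former cyclobutanone carbonyl into the acyl donor for C3'; no stereocentre is touched.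

Step 8
Reactants: 10 N-methoxy-N-methyl-2-(3-endo-hydroxy-6,6-dimethoxy-5-endo-methyl-7-oxabicyclo[2.2.1]heptan-2-endo-yl)acetamide
Product: 11 N-methoxy-N-methyl-2-{6,6-dimethoxy-5-endo-methyl-3-endo-[(triethylsilyl)oxy]-7-oxabicyclo[2.2.1]heptan-2-endo-yl}acetamide
Conditions: TESCl, imidazole, DMF, 0 °C → rt
Reagents that add atoms: chlorotriethylsilane CC[Si](Cl)(CC)CC
Why: Silylation of the secondary alcohol should block relactonisation and protect 5-OH through the organolithium and boron steps; no stereocentre is touched.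

Step 9
Reactants: 11 N-methoxy-N-methyl-2-{6,6-dimethoxy-5-endo-methyl-3-endo-[(triethylsilyl)oxy]-7-oxabicyclo[2.2.1]heptan-2-endo-yl}acetamide
Product: 15 N-methoxy-N-methyl-2-{6,6-dimethoxy-5-endo-methyl-3-endo-[(triethylsilyl)oxy]-7-oxabicyclo[2.2.1]heptan-2-endo-yl}prop-2-enamide, via lithium enolate 12 (not isolated), via Mannich base 13 (not isolated), via trimethylammonium iodide 14 (not isolated)
Conditions: LDA (1.2 equiv), THF, −78 °C; Me2N=CH2 I (1.5 equiv), −78 → 0 °C; then MeI (10 equiv), rt; then DBU (3 equiv), rt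
Reagents that add atoms: N,N-dimethylmethyleneiminium iodide C=[N+](C)C.[I-]
Why: Mannich reaction of the amide enolate with Eschenmoser's salt, N-methylation and E1cB (Hofmann-type) elimination amount to an α-methylenation that should put the C1' methylene on C2'; the α-stereocentre of 13 and 14 is erased in the elimination.

Step 10
Reactants: 15 N-methoxy-N-methyl-2-{6,6-dimethoxy-5-endo-methyl-3-endo-[(triethylsilyl)oxy]-7-oxabicyclo[2.2.1]heptan-2-endo-yl}prop-2-enamide
Product: 16 3-{6,6-dimethoxy-5-endo-methyl-3-endo-[(triethylsilyl)oxy]-7-oxabicyclo[2.2.1]heptan-2-endo-yl}but-3-en-2-one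
Conditions: MeLi (1.3 equiv), THF, −78 °C; aq. NH4Cl
Reagents that add atoms: methyllithium [Li]C
Why: Weinreb ketone synthesis, in which the chelated tetrahedral intermediate from 1,2-addition of methyllithium should collapse only on work-up and give the methyl enone without over-addition.

Step 11
Reactants: 17 methyl 2-hydroxy-2-methylpropanoate
Product: 18 methyl 2-methyl-2-[(triethylsilyl)oxy]propanoate
Conditions: TESOTf, 2,6-lutidine, CH2Cl2, 0 °C
Reagents that add atoms: triethylsilyl trifluoromethanesulfonate CC[Si](CC)(CC)OS(=O)(=O)C(F)(F)F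
Why: Silylation of the tertiary alcohol with the reactive silyl triflate should proceed cleanly; no stereocentre is present.

Step 12
Reactants: 18 methyl 2-methyl-2-[(triethylsilyl)oxy]propanoate
Product: 19 2-methyl-2-[(triethylsilyl)oxy]propanal
Conditions: DIBAL-H (1.05 equiv), CH2Cl2, −78 °C; Rochelle salt
Reagents that add atoms: none
Why: Partial reduction of the ester at −78 °C, where the aluminium hemiacetal collapses only on work-up, should give the non-enolisable α-silyloxy aldehyde.

Step 13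
Reactants: 16 3-{6,6-dimethoxy-5-endo-methyl-3-endo-[(triethylsilyl)oxy]-7-oxabicyclo[2.2.1]heptan-2-endo-yl}but-3-en-2-one, 19 2-methyl-2-[(triethylsilyl)oxy]propanal
Product: 21 (5S)-5-hydroxy-6-methyl-2-{6,6-dimethoxy-5-endo-methyl-3-endo-[(triethylsilyl)oxy]-7-oxabicyclo[2.2.1]heptan-2-endo-yl}-6-[(triethylsilyl)oxy]hept-1-en-3-one, via enol borinate 20 (not isolated)
Conditions: (+)-Ipc2BCl (1.4 equiv), Et3N (1.6 equiv), Et2O, −78 → 0 °C; 19, −78 → −20 °C; pH 7 buffer, MeOH, 30% H2O2, 0 °C
Reagents that add atoms: none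
Why: Paterson boron aldol reaction, in which the kinetic enol borinate of the methyl ketone should add to the aldehyde through a cyclic six-membered transition state with the isopinocampheyl ligands exposing the aldehyde Si face, setting C5' as (S).

Step 14
Reactants: 21 (5S)-5-hydroxy-6-methyl-2-{6,6-dimethoxy-5-endo-methyl-3-endo-[(triethylsilyl)oxy]-7-oxabicyclo[2.2.1]heptan-2-endo-yl}-6-[(triethylsilyl)oxy]hept-1-en-3-one
Product: 22 (3S,5S)-6-methyl-2-{6,6-dimethoxy-5-endo-methyl-3-endo-[(triethylsilyl)oxy]-7-oxabicyclo[2.2.1]heptan-2-endo-yl}-6-[(triethylsilyl)oxy]hept-1-ene-3,5-diol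
Conditions: Me4NBH(OAc)3 (5 equiv), MeCN/AcOH (1:1), −30 °C
Reagents that add atoms: none
Why: Evans–Saksena hydroxyl-directed reduction, in which the C5' hydroxyl should bind the triacetoxyborohydride and deliver hydride intramolecularly through a chair-like transition state, giving the 1,3-anti diol, i.e. (3'S), with 1,2-selectivity at the enone.

Step 15
Reactants: 22 (3S,5S)-6-methyl-2-{6,6-dimethoxy-5-endo-methyl-3-endo-[(triethylsilyl)oxy]-7-oxabicyclo[2.2.1]heptan-2-endo-yl}-6-[(triethylsilyl)oxy]hept-1-ene-3,5-diol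
Product: 24 (4S,5S,6R)-4,6-dihydroxy-2-methyl-5-[(3S,5S)-3,5,6-trihydroxy-6-methylhept-1-en-2-yl]cyclohex-2-en-1-one, via bridged ketone 23 (not isolated)
Conditions: 1 M aq. HCl/THF (1:3), rt; NaHCO3 to pH 7; then DBU (0.3 equiv), CH2Cl2/MeOH, 0 °C
Reagents that add atoms: water O
Why: Aqueous acid should hydrolyse the ketal and both silyl ethers, after which the amidine base should trigger E1cB β-elimination of the oxygen bridge from the C2 ketone (only C1 can enolise, C3 being a bridgehead), cleaving C6–O to give the C6=C1 enone while the bridge oxygen stays on C3 with its configuration.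

Step 16
Reactants: 24 (4S,5S,6R)-4,6-dihydroxy-2-methyl-5-[(3S,5S)-3,5,6-trihydroxy-6-methylhept-1-en-2-yl]cyclohex-2-en-1-one
Product: 25 (4S,5S,6R)-4,6-dihydroxy-5-{(3S)-3-hydroxy-4-[(4S)-2,2,5,5-tetramethyl-1,3-dioxolan-4-yl]but-1-en-2-yl}-2-methylcyclohex-2-en-1-one
Conditions: 2,2-dimethoxypropane (3 equiv), PPTS (10 mol%), acetone, 0 °C → rt
Reagents that add atoms: 2,2-dimethoxypropane COC(C)(C)OC
Why: Acid-catalysed transacetalisation should form the five-membered isopropylidene acetal on the only vicinal diol (C5'/C6'), the anti-1,3 and isolated hydroxyls giving no stable acetonide.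

Step 17
Reactants: 25 (4S,5S,6R)-4,6-dihydroxy-5-{(3S)-3-hydroxy-4-[(4S)-2,2,5,5-tetramethyl-1,3-dioxolan-4-yl]but-1-en-2-yl}-2-methylcyclohex-2-en-1-one
Product: 26 (1R,3R,4S,5R,6R)-3,5-dihydroxy-4-{(3S)-3-hydroxy-4-[(4S)-2,2,5,5-tetramethyl-1,3-dioxolan-4-yl]but-1-en-2-yl}-1-methyl-7-oxabicyclo[4.1.0]heptan-2-one
Conditions: t-BuOOH (anhydrous, 3 equiv), n-BuLi (2.5 equiv), THF, −78 → −20 °C; aq. NH4Cl
Reagents that add atoms: tert-butyl hydroperoxide CC(C)(C)OO
Why: Hydroxyl-directed Weitz–Scheffer epoxidation, in which lithium tert-butylperoxide held by the C5 hydroxyl (and by the C3' hydroxyl on the same face) should add to C6 syn to 5-OH and anti to 3-OH, closure of the enolate onto the O–O bond then giving the cis epoxide and setting C6 and C1 as (R,R).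

Step 18
Reactants: 26 (1R,3R,4S,5R,6R)-3,5-dihydroxy-4-{(3S)-3-hydroxy-4-[(4S)-2,2,5,5-tetramethyl-1,3-dioxolan-4-yl]but-1-en-2-yl}-1-methyl-7-oxabicyclo[4.1.0]heptan-2-one
Product: 27 (1R,3R,4S,5R,6R)-1-methyl-4-{(3S)-3-{[(2Z)-2-methylbut-2-enoyl]oxy}-4-[(4S)-2,2,5,5-tetramethyl-1,3-dioxolan-4-yl]but-1-en-2-yl}-2-oxo-7-oxabicyclo[4.1.0]heptane-3,5-diyl bis[(2Z)-2-methylbut-2-enoate]
Conditions: angelic acid (6 equiv), 2,4,6-trichlorobenzoyl chloride (6 equiv), Et3N (7 equiv), toluene, rt; then 26, toluene, 80 °C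
Reagents that add atoms: angelic acid C/C=C(/C)C(=O)O
Why: Yamaguchi-type esterification through the mixed anhydride, run without a nucleophilic catalyst so that the (Z)-enoate is not isomerised to the (E)-tiglate, should acylate the three secondary hydroxyls while the acetonide masks the other two; no stereocentre is changed.

Step 19
Reactants: 27 (1R,3R,4S,5R,6R)-1-methyl-4-{(3S)-3-{[(2Z)-2-methylbut-2-enoyl]oxy}-4-[(4S)-2,2,5,5-tetramethyl-1,3-dioxolan-4-yl]but-1-en-2-yl}-2-oxo-7-oxabicyclo[4.1.0]heptane-3,5-diyl bis[(2Z)-2-methylbut-2-enoate]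
Product: 28 (1R,3R,4S,5R,6R)-4-[(3S,5S)-5,6-dihydroxy-6-methyl-3-{[(2Z)-2-methylbut-2-enoyl]oxy}hept-1-en-2-yl]-1-methyl-2-oxo-7-oxabicyclo[4.1.0]heptane-3,5-diyl bis[(2Z)-2-methylbut-2-enoate] (CNP0210092.1)
Conditions: AcOH/H2O (4:1), 40 °C
Reagents that add atoms: none
Why: Mild aqueous-acid hydrolysis of the isopropylidene acetal should release the 5',6'-diol and give the target, the α,β-epoxy ketone and the angelates being stable to these conditions and the syn-disposed C5 ester being unable to open the epoxide by neighbouring-group attack.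

**Compound list**

1 | 3,4-dibromofuran | Brc1cocc1Br | starting material
2 | 4-bromofuran-3-yllithium | [Li]c1cocc1Br | intermediate
3 | 3-bromo-4-methylfuran | Cc1cocc1Br | intermediate
4 | 3-methoxy-4-methylfuran | COc1cocc1C | intermediate
5 | 3-bromocyclobutan-1-one | O=C1CC(Br)C1 | starting material
6 | cyclobut-2-en-1-one | O=C1C=CC1 | intermediate
7 | endo-7-methoxy-8-methyl-9-oxatricyclo[4.2.1.0(2,5)]non-7-en-3-one | O=C1C[C@H]2[C@@H]1[C@@H]3O[C@H]2C(OC)=C3C | intermediate
8 | endo-7,7-dimethoxy-8-endo-methyl-9-oxatricyclo[4.2.1.0(2,5)]nonan-3-one | O=C1C[C@H]2[C@@H]1[C@@H]3O[C@H]2C(OC)(OC)[C@@H]3C | intermediate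
9 | 8,8-dimethoxy-9-endo-methyl-3,10-dioxatricyclo[5.2.1.0(2,6)]decan-4-one | O=C1C[C@H]2[C@@H](O1)[C@@H]3O[C@H]2C(OC)(OC)[C@@H]3C | intermediate
10 | N-methoxy-N-methyl-2-(3-endo-hydroxy-6,6-dimethoxy-5-endo-methyl-7-oxabicyclo[2.2.1]heptan-2-endo-yl)acetamide | CON(C)C(=O)C[C@H]1[C@@H](O)[C@@H]2O[C@H]1C(OC)(OC)[C@@H]2C | intermediate
11 | 3-O-triethylsilyl ether of 10 | CON(C)C(=O)C[C@H]1[C@@H](O[Si](CC)(CC)CC)[C@@H]2O[C@H]1C(OC)(OC)[C@@H]2C | intermediate
12 | lithium (Z)-enolate of 11 | [Li]O/C(N(C)OC)=C\[C@H]1[C@@H](O[Si](CC)(CC)CC)[C@@H]2O[C@H]1C(OC)(OC)[C@@H]2C | intermediate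
13 | Mannich base: 3-(dimethylamino)-N-methoxy-N-methyl-2-(bicyclic unit of 11)propanamide, epimers at the α-carbon | CON(C)C(=O)C(CN(C)C)[C@H]1[C@@H](O[Si](CC)(CC)CC)[C@@H]2O[C@H]1C(OC)(OC)[C@@H]2C | intermediate
14 | N-methyl quaternary ammonium iodide of 13 | CON(C)C(=O)C(C[N+](C)(C)C)[C@H]1[C@@H](O[Si](CC)(CC)CC)[C@@H]2O[C@H]1C(OC)(OC)[C@@H]2C.[I-] | intermediate
15 | N-methoxy-N-methyl-2-{6,6-dimethoxy-5-endo-methyl-3-endo-[(triethylsilyl)oxy]-7-oxabicyclo[2.2.1]heptan-2-endo-yl}prop-2-enamide | C=C([C@H]1[C@@H](O[Si](CC)(CC)CC)[C@@H]2O[C@H]1C(OC)(OC)[C@@H]2C)C(=O)N(C)OC | intermediate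
16 | 3-{6,6-dimethoxy-5-endo-methyl-3-endo-[(triethylsilyl)oxy]-7-oxabicyclo[2.2.1]heptan-2-endo-yl}but-3-en-2-one | C=C([C@H]1[C@@H](O[Si](CC)(CC)CC)[C@@H]2O[C@H]1C(OC)(OC)[C@@H]2C)C(C)=O | intermediate
17 | methyl 2-hydroxy-2-methylpropanoate | COC(=O)C(C)(C)O | starting material
18 | methyl 2-methyl-2-[(triethylsilyl)oxy]propanoate | COC(=O)C(C)(C)O[Si](CC)(CC)CC | intermediate
19 | 2-methyl-2-[(triethylsilyl)oxy]propanal | O=CC(C)(C)O[Si](CC)(CC)CC | intermediate
20 | diisopinocampheylboron enolate of 16 | C=C(OB([C@H]1C[C@H]2C[C@H](C2(C)C)[C@@H]1C)[C@H]1C[C@H]2C[C@H](C2(C)C)[C@@H]1C)C(=C)[C@H]1[C@@H](O[Si](CC)(CC)CC)[C@@H]2O[C@H]1C(OC)(OC)[C@@H]2C | intermediate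
21 | (5S)-5-hydroxy-6-methyl-2-(bicyclic unit of 16)-6-[(triethylsilyl)oxy]hept-1-en-3-one | C=C([C@H]1[C@@H](O[Si](CC)(CC)CC)[C@@H]2O[C@H]1C(OC)(OC)[C@@H]2C)C(=O)C[C@H](O)C(C)(C)O[Si](CC)(CC)CC | intermediate
22 | (3S,5S)-6-methyl-2-(bicyclic unit of 16)-6-[(triethylsilyl)oxy]hept-1-ene-3,5-diol | C=C([C@H]1[C@@H](O[Si](CC)(CC)CC)[C@@H]2O[C@H]1C(OC)(OC)[C@@H]2C)[C@H](C[C@H](O)C(C)(C)O[Si](CC)(CC)CC)O | intermediate
23 | 5-endo-hydroxy-3-endo-methyl-6-endo-[(3S,5S)-3,5,6-trihydroxy-6-methylhept-1-en-2-yl]-7-oxabicyclo[2.2.1]heptan-2-one | C=C([C@H]1[C@@H](O)[C@@H]2O[C@H]1C(=O)[C@@H]2C)[C@H](C[C@H](O)C(C)(C)O)O | intermediate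
24 | (4S,5S,6R)-4,6-dihydroxy-2-methyl-5-[(3S,5S)-3,5,6-trihydroxy-6-methylhept-1-en-2-yl]cyclohex-2-en-1-one | C=C([C@H]1[C@@H](O)C=C(C)C(=O)[C@@H]1O)[C@H](C[C@H](O)C(C)(C)O)O | intermediate
25 | (4S,5S,6R)-4,6-dihydroxy-5-{(3S)-3-hydroxy-4-[(4S)-2,2,5,5-tetramethyl-1,3-dioxolan-4-yl]but-1-en-2-yl}-2-methylcyclohex-2-en-1-one | C=C([C@H]1[C@@H](O)C=C(C)C(=O)[C@@H]1O)[C@H](C[C@@H]1OC(C)(C)OC1(C)C)O | intermediate
26 | (1R,3R,4S,5R,6R)-3,5-dihydroxy-4-{(3S)-3-hydroxy-4-[(4S)-2,2,5,5-tetramethyl-1,3-dioxolan-4-yl]but-1-en-2-yl}-1-methyl-7-oxabicyclo[4.1.0]heptan-2-one | C=C([C@H]1[C@@H](O)[C@H]2O[C@@]2(C)C(=O)[C@@H]1O)[C@H](C[C@@H]1OC(C)(C)OC1(C)C)O | intermediate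
27 | tris-angelate of 26 | C=C([C@H]1[C@@H](OC(=O)/C(C)=C\C)[C@H]2O[C@@]2(C)C(=O)[C@@H]1OC(=O)/C(C)=C\C)[C@H](C[C@@H]1OC(C)(C)OC1(C)C)OC(=O)/C(C)=C\C | intermediate
28 | (1R,3R,4S,5R,6R)-4-[(3S,5S)-5,6-dihydroxy-6-methyl-3-{[(2Z)-2-methylbut-2-enoyl]oxy}hept-1-en-2-yl]-1-methyl-2-oxo-7-oxabicyclo[4.1.0]heptane-3,5-diyl bis[(2Z)-2-methylbut-2-enoate] | C=C([C@H]1[C@@H](OC(=O)/C(C)=C\C)[C@H]2O[C@@]2(C)C(=O)[C@@H]1OC(=O)/C(C)=C\C)[C@H](C[C@H](O)C(C)(C)O)OC(=O)/C(C)=C\C | target

**Step count and risks**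

Total steps: 19. Longest linear sequence: 16 steps (1, 2, 4–10, 13–19, from 3,4-dibromofuran).

Steps most likely to fail:

Step 4. The strongly acidic catalyst may decompose the electron-rich furan, a conjugate addition with rearomatisation may compete, or the enantioface discrimination may be too low. The fallback sets out from 4 and 6 and comes back at 10. The cycloaddition is run without catalyst (CH2Cl2, 0 °C → rt) and should give the same endo adduct as the racemate, that is 7 together with the enantiomeric adduct F1. Steps 5–7 are applied unchanged to the racemate and give 8 with the enantiomeric ketal F2, 9 with the enantiomeric lactone F3, and 10 with the enantiomeric hydroxy amide F4. Esterification with (S)-2-methoxy-2-phenylacetic acid (DCC, DMAP, CH2Cl2) then gives two diastereomers separable on silica, the (S)-O-methylmandelate of 10 F5 and the (S)-O-methylmandelate of the enantiomer F6. K2CO3/MeOH cleaves F5 and returns 10.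

Step 17. The peroxide may attack the enone face anti to the C4 and C5 substituents (poor facial selectivity), or the base may isomerise the γ-hydroxy enone. The fallback sets out from 25 and comes back at 27, moving the epoxidation to the allylic-alcohol oxidation level. Compound 25 is tris-angeloylated under the conditions of step 18 to the enone tris-angelate F7. Luche reduction (NaBH4, CeCl3·7H2O, MeOH, −78 °C) should give the allylic alcohol F8 with the new C2 hydroxyl trans to the C3 ester. VO(acac)2/t-BuOOH (CH2Cl2, 0 °C) should deliver oxygen syn to that hydroxyl to give the epoxy alcohol F9, and Dess–Martin periodinane restores the C2 ketone, giving 27.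

Step 18. The (Z)-2-methylbut-2-enoyl unit may isomerise to the (E)-isomer during acylation, and acylation of the three hindered hydroxyls may stay incomplete. The fallback sets out from 26 and comes back at 27, building the enoates in place instead of transferring them. The three hydroxyls are esterified with 2-[bis(2-methylphenoxy)phosphoryl]propanoic acid (DCC, DMAP, CH2Cl2) to the tris(phosphonopropionate) F10. A Z-selective Horner–Wadsworth–Emmons olefination of the Ando type with acetaldehyde (NaI, DBU, THF, −78 → 0 °C) should then give 27.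

**Further compounds**

F1 | step 4 | enantiomer of 7 | O=C1C[C@@H]2[C@H]1[C@H]3O[C@@H]2C(OC)=C3C
F2 | step 4 | enantiomer of 8 | O=C1C[C@@H]2[C@H]1[C@H]3O[C@@H]2C(OC)(OC)[C@H]3C
F3 | step 4 | enantiomer of 9 | O=C1C[C@@H]2[C@H](O1)[C@H]3O[C@@H]2C(OC)(OC)[C@H]3C
F4 | step 4 | enantiomer of 10 | CON(C)C(=O)C[C@@H]1[C@H](O)[C@H]2O[C@@H]1C(OC)(OC)[C@H]2C
F5 | step 4 | (S)-O-methylmandelate ester of 10 | CON(C)C(=O)C[C@H]1[C@@H](OC(=O)[C@@H](OC)c3ccccc3)[C@@H]2O[C@H]1C(OC)(OC)[C@@H]2C
F6 | step 4 | (S)-O-methylmandelate ester of the enantiomer of 10 | CON(C)C(=O)C[C@@H]1[C@H](OC(=O)[C@@H](OC)c3ccccc3)[C@H]2O[C@@H]1C(OC)(OC)[C@H]2C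
F7 | step 17 | tris-angelate of enone 25 | C=C([C@H]1[C@@H](OC(=O)/C(C)=C\C)C=C(C)C(=O)[C@@H]1OC(=O)/C(C)=C\C)[C@H](C[C@@H]1OC(C)(C)OC1(C)C)OC(=O)/C(C)=C\C
F8 | step 17 | C2 allylic alcohol from F7 (2-OH trans to the C3 ester) | C=C([C@H]1[C@@H](OC(=O)/C(C)=C\C)C=C(C)[C@@H](O)[C@@H]1OC(=O)/C(C)=C\C)[C@H](C[C@@H]1OC(C)(C)OC1(C)C)OC(=O)/C(C)=C\C
F9 | step 17 | epoxy alcohol from F8 (epoxide syn to 2-OH) | C=C([C@H]1[C@@H](OC(=O)/C(C)=C\C)[C@H]2O[C@@]2(C)[C@@H](O)[C@@H]1OC(=O)/C(C)=C\C)[C@H](C[C@@H]1OC(C)(C)OC1(C)C)OC(=O)/C(C)=C\C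
F10 | step 18 | tris{2-[bis(2-methylphenoxy)phosphoryl]propanoate} of 26 | C=C([C@H]1[C@@H](OC(=O)C(C)P(=O)(Oc3ccccc3C)Oc3ccccc3C)[C@H]2O[C@@]2(C)C(=O)[C@@H]1OC(=O)C(C)P(=O)(Oc3ccccc3C)Oc3ccccc3C)[C@H](C[C@@H]1OC(C)(C)OC1(C)C)OC(=O)C(C)P(=O)(Oc3ccccc3C)Oc3ccccc3C
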